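A slow event in these flasks is the leak of target into side product, and a share read at the end of a short run measures that leak against the length of the run.

in all of them: solid substrate 23 mM; protic impurity 2.30 mM; time 4.0 min

| flask | partner | second substrate | remark |
|---|---|---|---|
| Thursday's | 23.0 mM (fed, over 2.5 min) | 23.0 mM | all else is in the flask from the start; the feed brings no volume worth counting |
| Tuesday's | 23.0 mM | 23.0 mM | everything together at the start |
| Sunday's | 23.0 mM | 23.0 mM (fed, over 2.5 min) | all else is in the flask from the start; the feed brings no volume worth counting |

    solid substrate ⇌ starting material, rate k1*(cs1 - [starting material]) while solid is left; crystals form when [starting material] > cs1 (cs1 = 19 mM, k1 = 0.425 s⁻¹)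
    starting material + partner ⇌ target (K2 = 2.62 M⁻¹, k2 = 1.06 M⁻¹ s⁻¹)
    partner + protic impurity → quenched reagent (k3 = 14.6 M⁻¹ s⁻¹)
    second substrate + partner ⇌ second product (K4 = 370 M⁻¹, k4 = 0.0255 M⁻¹ s⁻¹)
    starting material + target → side product (k5 = 0.0465 M⁻¹ s⁻¹)

- percentages count the solid substrate that a species holds: one side product counts as two
- solid, in amounts per volume of the solution: solid substrate
- at the start none of the solid substrate is in solution
- run time (Thursday's): 4.0 min

1. the flask that comes out highest in share of target in target plus side product, or "all alike" when all lie within 1.5 percentage points (Thursday's / Tuesday's / Sunday's / all alike)
2. share of target in target plus side product at the end, Thursday's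
3. share of target in target plus side product at the end, Tuesday's
4. share of target in target plus side product at the end, Sunday's

While solid lasts, starting material stays near 82.6% of the solid charge, so the leak is pseudo-first-order in target. The side-product clock, the time in which target at a steady level gives side product holding as much solid substrate as itself, is 9.43 min. Solid refills the solution in 2.35 s and target falls back in 2.47 s, both far shorter than the clock, so target follows free partner. Call the age of the target its time integral divided by its final level. The level then cancels, and the share is one over one plus age divided by clock.

The curve for Tuesday's, with target taken as level so that age equals time, starts at one with slope 0.106 min⁻¹ downward, and bends gently as age grows. In Tuesday's, target and side product would hold equal solid substrate at an age of one clock, which is longer than the run. At 4.0 min the curve stands at 70.2%. Sunday's gets the same figure in this reckoning, because its partner is charged at the start and second substrate, whose forward half-life by step 4 at Tuesday's charges is 20 min, reacts over a time longer than the run. In Thursday's, the fed charge of partner, taken as a whole, arrives 1.25 min after the start on average, so the age is reckoned as 2.75 min and the share as 77.4%.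

The forecast, noting that on Thursday's “partner builds up slowly”, named Thursday's, with 77.2% for Thursday's, 69.2% for Tuesday's and 69.3% for Sunday's. For Tuesday's it stands 1 percentage point below this reckoning.

The flask gives Thursday's as highest, at 77.5%, against 69.3% for Tuesday's and 69.4% for Sunday's. Tuesday's ends with starting material at 82.6% and 12.0% of the charge still solid, and its share moves by 5 points at a solid charge of 67.4% of the present one. Put back through the clock, the shares read as ages of 4.18 min for Tuesday's and 2.74 min for Thursday's.

Tuesday's read at 1.5 min has, with target taken as level, an age equal to that time, so the clock gives 86.3%. The computed share is 86.7%.

The numbers stand for no real mixture; no experiment stands behind them.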